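**Plan**

1. Retrosynthesis (lignan numbering: C7/C7′ = ArCH2, C8/C8′ = methines, C9/C9′ = CH2O; unprimed = veratryl half): free the phenol from a benzyl ether and cut the two C9/C9′ O–acetyl bonds; take the 1,4-diol back to a trans-α,β-dibenzyl-γ-lactone whose C9′ is the surviving carbon of a cleaved propenyl group; cut C8–C8′ (with an allylic C–O bond) by an Ireland–Claisen transform; cut the ester C–O bond and the allylic C=C (cross-metathesis).
2. Forward: O-benzyl allylsyringol and (R)-but-3-en-2-ol are joined by cross-metathesis; the allylic alcohol is esterified with 3-(3,4-dimethoxyphenyl)propanoic acid; the [3,3] shift joins the two C6C3 halves at C8–C8′; C=C cleavage, lactone reduction, acetylation and debenzylation follow. The target has no ring besides the two arenes; the lactone is transient.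
3. Stereochemistry: the only external source is the carbinol centre of (R)-but-3-en-2-ol. It is relayed to C8′ through the chair transition state, C8 is set relative to C8′ by the Z ketene-acetal geometry (syn), and the carbinol carbon is then excised.
4. Enabling feature: the acyclic C9(O)–C8(H)(CH2Ar)–C8′(H)(CH2Ar′)–C9′(O) array between the veratryl and syringyl rings. With C9 at the carboxyl level and C9′ as a masked vinyl carbon, C8–C8′ is the new σ-bond of a γ,δ-unsaturated acid; because both arms end as identical CH2OAc groups, either half can be the acid or the allyl partner.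

Key step: step 4

Remark (assumption): compounds 1, 3 and 5 are taken as purchased; the target is (8R,8′R), and the sense of induction in step 4 is derived from the chair model, not from experiment.

**Route**

Step 1
Reactants: 1 4-allyl-2,6-dimethoxyphenol
Product: 2 5-allyl-2-(benzyloxy)-1,3-dimethoxybenzene
Conditions: BnBr, K2CO3, DMF, 60 °C
Reagents that add atoms: benzyl bromide, BrCc1ccccc1
Why: Williamson etherification of the only acidic site; the benzyl ether should survive Ru carbenes, LDA, brief ozone exposure, LiAlH4 and Ac2O and later fall to hydrogenolysis without touching acetates, and no stereocentre is involved.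

Step 2
Reactants: 2 5-allyl-2-(benzyloxy)-1,3-dimethoxybenzene; 3 (R)-but-3-en-2-ol (excess)
Product: 4 (R,E)-5-[4-(benzyloxy)-3,5-dimethoxyphenyl]pent-3-en-2-ol
Conditions: Hoveyda–Grubbs II (cat.), 1,4-benzoquinone (cat.), CH2Cl2, 40 °C
Reagents that add atoms: none
Why: Olefin cross-metathesis between a fast-reacting allylarene and an excess of the slower secondary allylic alcohol should give the hetero-coupled 1,2-disubstituted alkene mainly as the E isomer, with benzoquinone suppressing Ru–H double-bond migration; the carbinol centre of 3 is a spectator and is carried over as R.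

Step 3
Reactants: 5 3-(3,4-dimethoxyphenyl)propanoic acid; 4 (R,E)-5-[4-(benzyloxy)-3,5-dimethoxyphenyl]pent-3-en-2-ol
Product: 7 (R,E)-5-[4-(benzyloxy)-3,5-dimethoxyphenyl]pent-3-en-2-yl 3-(3,4-dimethoxyphenyl)propanoate, via 3-(3,4-dimethoxyphenyl)propanoyl chloride 6 (not isolated)
Conditions: 5, (COCl)2, DMF (cat.), CH2Cl2, 0 °C → rt, evaporate; then 4, pyridine, DMAP (cat.), CH2Cl2, 0 °C → rt
Reagents that add atoms: oxalyl chloride, O=C(Cl)C(Cl)=O (supplies the Cl of 6 only)
Why: Acid chloride formation (Vilsmeier-type activation by catalytic DMF) followed by DMAP-catalysed acylation; only the O–H bond of 4 reacts, so the R carbinol configuration and the E alkene are retained.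

Step 4
Reactants: 7 (R,E)-5-[4-(benzyloxy)-3,5-dimethoxyphenyl]pent-3-en-2-yl 3-(3,4-dimethoxyphenyl)propanoate
Product: 10 (2R,3S,E)-3-[4-(benzyloxy)-3,5-dimethoxybenzyl]-2-(3,4-dimethoxybenzyl)hex-4-enoic acid, via (Z)-trimethylsilyl ketene acetal of 7 8 (not isolated), via trimethylsilyl (2R,3S,E)-3-[4-(benzyloxy)-3,5-dimethoxybenzyl]-2-(3,4-dimethoxybenzyl)hex-4-enoate 9 (not isolated)
Conditions: LDA, THF/DMPU (55:45), −78 °C; TMSCl, −78 °C → rt, then 50 °C; 1 M HCl, rt
Reagents that add atoms: chlorotrimethylsilane, C[Si](C)(C)Cl (supplies the Me3Si of 8 and 9 only)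
Why: Ireland–Claisen [3,3]-sigmatropic rearrangement: DMPU-solvated LDA should deprotonate 7 through an open transition state to the enolate with the ArCH2 group cis to O–Li, which is trapped as Z ketene acetal 8 and rearranges suprafacially through a chair transition state with allylic C–O cleavage and C8–C8′ formation; the closest known reaction type is the ester-enolate Claisen rearrangement of alkanoates of (E)-configured secondary allylic alcohols, in which Z ketene acetals give syn acids with 1,3-chirality transfer. No ring is closed, the six-membered array existing only in the transition state. C8′ (C3 of 10) is controlled by the carbinol stereocentre: its methyl group sits equatorial in the chair, so the new bond forms on the alkene face from which the (R)-C–O bond departs, which corresponds to 8′R in the target. C8 (C2 of 10) is controlled by the ketene-acetal geometry: a Z acetal and an E alkene in a chair place both benzylic groups equatorial, i.e. syn, which is the (8R,8′R) relationship. The step needs Z-selective enolisation (secured by the DMPU cosolvent), chair over boat (normal for acyclic substrates) and the equatorial-methyl chair (the axial alternative suffers 1,3-diaxial strain and would give the Z alkene); the ester α-CH2 is the only site acidic enough for LDA at −78 °C.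

Step 5
Reactants: 10 (2R,3S,E)-3-[4-(benzyloxy)-3,5-dimethoxybenzyl]-2-(3,4-dimethoxybenzyl)hex-4-enoic acid
Product: 13 (3R,4R)-4-[4-(benzyloxy)-3,5-dimethoxybenzyl]-3-(3,4-dimethoxybenzyl)dihydrofuran-2(3H)-one, via (2R,3R)-3-[4-(benzyloxy)-3,5-dimethoxybenzyl]-2-(3,4-dimethoxybenzyl)-4-oxobutanoic acid 11 (not isolated), via (2R,3R)-3-[4-(benzyloxy)-3,5-dimethoxybenzyl]-2-(3,4-dimethoxybenzyl)-4-hydroxybutanoic acid 12 (not isolated)
Conditions: O3, CH2Cl2/MeOH, Sudan III indicator, −78 °C; NaBH4, −78 → 0 °C; 2 M HCl, rt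
Reagents that add atoms: ozone, [O-][O+]=O
Why: Ozonolysis (1,3-dipolar cycloaddition/cycloreversion) should cleave the isolated 1,2-disubstituted alkene much faster than the alkoxyarenes when ozone uptake is limited by the indicator, borohydride reduces the peroxidic intermediates, aldehyde 11 (before its α-centre can enolise) and the acetaldehyde fragment, and acidification closes hydroxy acid 12 to the γ-lactone by 5-exo-trig acyl substitution; both stereocentres are untouched, and the lactone is a convenient point for upgrading diastereomeric purity by crystallisation.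

Step 6
Reactants: 13 (3R,4R)-4-[4-(benzyloxy)-3,5-dimethoxybenzyl]-3-(3,4-dimethoxybenzyl)dihydrofuran-2(3H)-one
Product: 14 (2R,3R)-2-[4-(benzyloxy)-3,5-dimethoxybenzyl]-3-(3,4-dimethoxybenzyl)butane-1,4-diol
Conditions: LiAlH4, THF, 0 °C → rt; Fieser work-up
Reagents that add atoms: none
Why: Hydride reduction of the lactone (acyl substitution to the lactol alkoxide, then aldehyde reduction) gives the 1,4-diol; no C–H bond at C8 or C8′ is broken, so the (R,R) configuration is retained, and the aryl and benzyl ethers are inert to LiAlH4.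

Step 7
Reactants: 14 (2R,3R)-2-[4-(benzyloxy)-3,5-dimethoxybenzyl]-3-(3,4-dimethoxybenzyl)butane-1,4-diol
Product: 15 (2R,3R)-2-[4-(benzyloxy)-3,5-dimethoxybenzyl]-3-(3,4-dimethoxybenzyl)butane-1,4-diyl diacetate
Conditions: Ac2O, pyridine, DMAP (cat.), CH2Cl2, rt
Reagents that add atoms: acetic anhydride, CC(=O)OC(C)=O
Why: DMAP-catalysed acetylation of the two primary hydroxyls; because the phenol is still a benzyl ether, only C9–OH and C9′–OH are acylated, which is what distinguishes the three hydroxyl groups of the target.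

Step 8
Reactants: 15 (2R,3R)-2-[4-(benzyloxy)-3,5-dimethoxybenzyl]-3-(3,4-dimethoxybenzyl)butane-1,4-diyl diacetate
Product: 16 Justin C, (2R,3R)-2-(3,4-dimethoxybenzyl)-3-(4-hydroxy-3,5-dimethoxybenzyl)butane-1,4-diyl diacetate
Conditions: H2 (1 atm), 10 % Pd/C, EtOAc, rt
Reagents that add atoms: none
Why: Heterogeneous hydrogenolysis cleaves the benzylic C–O bond of the aryl benzyl ether, while the acetates, the aryl methyl ethers and the non-benzylic C9/C9′–O bonds are stable, so the syringyl phenol should be released without loss or migration of acetyl groups and with the stereocentres untouched.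

**Compound list**

1 | 4-allyl-2,6-dimethoxyphenol | C=CCc1cc(OC)c(O)c(OC)c1 | starting material
2 | 5-allyl-2-(benzyloxy)-1,3-dimethoxybenzene | C=CCc1cc(OC)c(OCc2ccccc2)c(OC)c1 | intermediate
3 | (R)-but-3-en-2-ol | C[C@@H](O)C=C | starting material
4 | (R,E)-5-[4-(benzyloxy)-3,5-dimethoxyphenyl]pent-3-en-2-ol | C[C@@H](O)/C=C/Cc1cc(OC)c(OCc2ccccc2)c(OC)c1 | intermediate
5 | 3-(3,4-dimethoxyphenyl)propanoic acid | COc1ccc(CCC(=O)O)cc1OC | starting material
6 | 3-(3,4-dimethoxyphenyl)propanoyl chloride | COc1ccc(CCC(=O)Cl)cc1OC | intermediate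
7 | (R,E)-5-[4-(benzyloxy)-3,5-dimethoxyphenyl]pent-3-en-2-yl 3-(3,4-dimethoxyphenyl)propanoate | COc1ccc(CCC(=O)O[C@H](C)/C=C/Cc2cc(OC)c(OCc3ccccc3)c(OC)c2)cc1OC | intermediate
8 | (Z)-trimethylsilyl ketene acetal of 7 (ArCH2 cis to OSiMe3; R carbinol, E alkene) | COc1ccc(C/C=C(\O[Si](C)(C)C)O[C@H](C)/C=C/Cc2cc(OC)c(OCc3ccccc3)c(OC)c2)cc1OC | intermediate
9 | trimethylsilyl (2R,3S,E)-3-[4-(benzyloxy)-3,5-dimethoxybenzyl]-2-(3,4-dimethoxybenzyl)hex-4-enoate | C[Si](C)(C)OC(=O)[C@H](Cc1ccc(OC)c(OC)c1)[C@@H](Cc1cc(OC)c(OCc2ccccc2)c(OC)c1)/C=C/C | intermediate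
10 | (2R,3S,E)-3-[4-(benzyloxy)-3,5-dimethoxybenzyl]-2-(3,4-dimethoxybenzyl)hex-4-enoic acid | OC(=O)[C@H](Cc1ccc(OC)c(OC)c1)[C@@H](Cc1cc(OC)c(OCc2ccccc2)c(OC)c1)/C=C/C | intermediate
11 | (2R,3R)-3-[4-(benzyloxy)-3,5-dimethoxybenzyl]-2-(3,4-dimethoxybenzyl)-4-oxobutanoic acid | OC(=O)[C@H](Cc1ccc(OC)c(OC)c1)[C@@H](Cc1cc(OC)c(OCc2ccccc2)c(OC)c1)C=O | intermediate
12 | (2R,3R)-3-[4-(benzyloxy)-3,5-dimethoxybenzyl]-2-(3,4-dimethoxybenzyl)-4-hydroxybutanoic acid | OC(=O)[C@H](Cc1ccc(OC)c(OC)c1)[C@@H](Cc1cc(OC)c(OCc2ccccc2)c(OC)c1)CO | intermediate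
13 | (3R,4R)-4-[4-(benzyloxy)-3,5-dimethoxybenzyl]-3-(3,4-dimethoxybenzyl)dihydrofuran-2(3H)-one | O=C1OC[C@H](Cc2cc(OC)c(OCc3ccccc3)c(OC)c2)[C@H]1Cc1ccc(OC)c(OC)c1 | intermediate
14 | (2R,3R)-2-[4-(benzyloxy)-3,5-dimethoxybenzyl]-3-(3,4-dimethoxybenzyl)butane-1,4-diol | COc1ccc(C[C@@H](CO)[C@H](CO)Cc2cc(OC)c(OCc3ccccc3)c(OC)c2)cc1OC | intermediate
15 | (2R,3R)-2-[4-(benzyloxy)-3,5-dimethoxybenzyl]-3-(3,4-dimethoxybenzyl)butane-1,4-diyl diacetate | COc1ccc(C[C@@H](COC(C)=O)[C@H](COC(C)=O)Cc2cc(OC)c(OCc3ccccc3)c(OC)c2)cc1OC | intermediate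
16 | Justin C, (2R,3R)-2-(3,4-dimethoxybenzyl)-3-(4-hydroxy-3,5-dimethoxybenzyl)butane-1,4-diyl diacetate | COc1ccc(C[C@@H](COC(C)=O)[C@H](COC(C)=O)Cc2cc(OC)c(O)c(OC)c2)cc1OC | target

**Step count and risks**

Total step count: 8. Longest linear sequence: 8 (1 → 2 → 4 → 7 → 10 → 13 → 14 → 15 → 16; acid 5 and alcohol 3 enter as purchased materials).

Steps most likely to fail:

Step 4. What may go wrong: leakage of the enolisation to the E ketene acetal (incomplete DMPU solvation, or enolate equilibration before silylation) or a competing boat transition state, either of which erodes the syn relationship at C8; C-silylation would lower conversion. Fallback (sets out from 4, returns at 13): the C8–C8′ relationship is built in two separate events. Johnson–Claisen rearrangement of 4 with triethyl orthoacetate (propionic acid cat., 140 °C) should give ethyl (R,E)-3-[4-(benzyloxy)-3,5-dimethoxybenzyl]hex-4-enoate F1 by the same chair-controlled chirality transfer to C8′, with no enolate geometry to control. Ozonolysis with NaBH4 work-up should give ethyl (R)-3-[4-(benzyloxy)-3,5-dimethoxybenzyl]-4-hydroxybutanoate F2, which on acidification closes to (R)-4-[4-(benzyloxy)-3,5-dimethoxybenzyl]dihydrofuran-2(3H)-one F3. Its lithium enolate (LiHMDS, THF, −78 °C) is alkylated with 3,4-dimethoxybenzyl bromide anti to the C4 substituent, which should give trans-lactone 13.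

Step 2. What may go wrong: Ru–H-mediated migration of the allyl double bond of 2 into conjugation (leading to chain-shortened cross-products), homodimerisation of 2, and incomplete E selectivity. Fallback (sets out from 2, returns at 4; compound 3 is then not needed): ozonolysis of the terminal alkene (O3, CH2Cl2, −78 °C; Me2S) to 2-[4-(benzyloxy)-3,5-dimethoxyphenyl]acetaldehyde F4; Wittig olefination with 1-(triphenylphosphoranylidene)propan-2-one (CH2Cl2, rt) to (E)-5-[4-(benzyloxy)-3,5-dimethoxyphenyl]pent-3-en-2-one F5; Corey–Bakshi–Shibata reduction ((S)-Me-CBS, catecholborane, toluene, −78 °C), in which the alkenyl group acts as the large substituent, should give 4 with the R carbinol centre.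

Step 5. What may go wrong: over-oxidation by ozone (attack on the electron-rich arene rings or on the benzylic ether C–H) and epimerisation α to the aldehyde before reduction. Fallback (sets out from 10, returns at 14, so that 13 and step 6 are bypassed): LiAlH4 reduction of 10 to (2R,3S,E)-3-[4-(benzyloxy)-3,5-dimethoxybenzyl]-2-(3,4-dimethoxybenzyl)hex-4-en-1-ol F6; dihydroxylation (OsO4 cat., NMO, acetone/H2O) to (2R,3R)-3-[4-(benzyloxy)-3,5-dimethoxybenzyl]-2-(3,4-dimethoxybenzyl)hexane-1,4,5-triol F7 (mixture of the two syn-diol diastereomers at C4/C5); NaIO4 cleavage (THF/H2O) to (2R,3R)-2-[4-(benzyloxy)-3,5-dimethoxybenzyl]-3-(3,4-dimethoxybenzyl)-4-hydroxybutanal F8, which is held as its lactol so that the α-centre should not enolise; NaBH4 (MeOH, 0 °C) to diol 14.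

**Further compounds**

F1 | step 4 | ethyl (R,E)-3-[4-(benzyloxy)-3,5-dimethoxybenzyl]hex-4-enoate | CCOC(=O)C[C@@H](Cc1cc(OC)c(OCc2ccccc2)c(OC)c1)/C=C/C
F2 | step 4 | ethyl (R)-3-[4-(benzyloxy)-3,5-dimethoxybenzyl]-4-hydroxybutanoate | CCOC(=O)C[C@@H](Cc1cc(OC)c(OCc2ccccc2)c(OC)c1)CO
F3 | step 4 | (R)-4-[4-(benzyloxy)-3,5-dimethoxybenzyl]dihydrofuran-2(3H)-one | O=C1C[C@@H](Cc2cc(OC)c(OCc3ccccc3)c(OC)c2)CO1
F4 | step 2 | 2-[4-(benzyloxy)-3,5-dimethoxyphenyl]acetaldehyde | O=CCc1cc(OC)c(OCc2ccccc2)c(OC)c1
F5 | step 2 | (E)-5-[4-(benzyloxy)-3,5-dimethoxyphenyl]pent-3-en-2-one | CC(=O)/C=C/Cc1cc(OC)c(OCc2ccccc2)c(OC)c1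
F6 | step 5 | (2R,3S,E)-3-[4-(benzyloxy)-3,5-dimethoxybenzyl]-2-(3,4-dimethoxybenzyl)hex-4-en-1-ol | OC[C@H](Cc1ccc(OC)c(OC)c1)[C@@H](Cc1cc(OC)c(OCc2ccccc2)c(OC)c1)/C=C/C
F7 | step 5 | (2R,3R)-3-[4-(benzyloxy)-3,5-dimethoxybenzyl]-2-(3,4-dimethoxybenzyl)hexane-1,4,5-triol (C4/C5 syn-diol, both diastereomers) | OC[C@H](Cc1ccc(OC)c(OC)c1)[C@@H](Cc1cc(OC)c(OCc2ccccc2)c(OC)c1)C(O)C(C)O
F8 | step 5 | (2R,3R)-2-[4-(benzyloxy)-3,5-dimethoxybenzyl]-3-(3,4-dimethoxybenzyl)-4-hydroxybutanal | OC[C@H](Cc1ccc(OC)c(OC)c1)[C@@H](Cc1cc(OC)c(OCc2ccccc2)c(OC)c1)C=O
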